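**Strategy.** The cyclohexenone ring is opened across C2–C3: rehydrating the C2=C3 alkene exposes a β-hydroxy ketone whose retro-aldol is a 1,5-keto-aldehyde, the open form of a 6-deoxyhex-5-enopyranoside. Ring atoms C4, C5 and C6, with their oxygens, are carbons 2, 3 and 4 of a 4-C-alkylated D-galacto pyranoside. In one operation, catalytic Hg(OCOCF3)2 in wet acetone hydrates the exocyclic enol ether, unzips the pyranose and closes the carbocycle by aldol addition; quaternary C6 forces enolisation toward the future C2. The precursor 15 is a methyl glycoside 5-ene carrying two PMB ethers, a free tertiary hydroxyl and the equatorial (Z)-heptadec-8-enyl chain.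

Key step: step 11

Remarks
- Numbering: target ring C1 (C=O), C2=C3, C4, C5, C6 (quaternary). Sugar positions carry the suffix s (C1s–C6s). PMB = 4-methoxybenzyl, TBS = tert-butyldimethylsilyl.
- Assumption: methyl 4,6-O-benzylidene-α-D-glucopyranoside (6) is bought as a catalogue compound; it is the one-step benzylidene acetal of methyl α-D-glucopyranoside.
- Naming: once C5s is trigonal, the prefix of 15 becomes β-L-arabino (C4s is then the reference centre). Its methoxy group is still the axial one of the α-D-galactoside 14.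
- Precursor design: the tertiary C4s hydroxyl stays free, so no protecting step is spent on it. The chain is carried as the finished (Z)-alkene, not as an alkyne, because divalent mercury hydrates alkynes. PMB is chosen because it comes off without hydrogenation.
- Stereocentres: C4 and C5 of the target are C2s and C3s of D-glucose and are never touched; C6 is set in step 7.

Step 1
Reactants: 1 1-decyne; 2 1,7-dibromoheptane
Product: 4 1-bromoheptadec-8-yne, via lithium dec-1-ynide 3 (not isolated)
Conditions: n-BuLi, THF, −78 °C; then 2 (3 equiv), DMPU, −78 °C → rt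
Reagents that add atoms: none
Why: Acetylide alkylation (SN2) at a primary bromide; the excess of the symmetrical dibromide, recoverable by distillation, should hold double alkylation down.

Step 2
Reactants: 4 1-bromoheptadec-8-yne
Product: 5 (Z)-1-bromoheptadec-8-ene
Conditions: H2 (1 atm), Pd/CaCO3 poisoned with Pb(OAc)2 (Lindlar catalyst), quinoline, hexane, rt
Reagents that add atoms: none
Why: Lindlar semihydrogenation delivers both hydrogens to one face of the alkyne on the poisoned palladium surface, which should give the (Z)-alkene and leave the primary C–Br bond alone.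

Step 3
Reactants: 6 methyl 4,6-O-[(R)-benzylidene]-α-D-glucopyranoside
Product: 7 methyl 4,6-O-[(R)-benzylidene]-2,3-di-O-(4-methoxybenzyl)-α-D-glucopyranoside
Conditions: NaH, PMBCl, Bu4NI (cat.), THF/DMF, 0 °C → rt
Reagents that add atoms: 4-methoxybenzyl chloride, COc1ccc(CCl)cc1
Why: Williamson etherification of the two free secondary hydroxyls; no stereocentre is involved.

Step 4
Reactants: 7 methyl 4,6-O-[(R)-benzylidene]-2,3-di-O-(4-methoxybenzyl)-α-D-glucopyranoside
Product: 8 methyl 2,3-di-O-(4-methoxybenzyl)-α-D-glucopyranoside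
Conditions: AcOH/H2O (4:1), 50 °C
Reagents that add atoms: none
Why: Acid-catalysed acetal hydrolysis; PMB ethers and the methyl glycoside should tolerate warm aqueous acetic acid.

Step 5
Reactants: 8 methyl 2,3-di-O-(4-methoxybenzyl)-α-D-glucopyranoside
Product: 9 methyl 6-O-(tert-butyldimethylsilyl)-2,3-di-O-(4-methoxybenzyl)-α-D-glucopyranoside
Conditions: TBSCl (1.1 equiv), imidazole, CH2Cl2, 0 °C
Reagents that add atoms: tert-butyldimethylsilyl chloride, CC(C)(C)[Si](C)(C)Cl
Why: Selective silyl ether formation; the bulky silyl chloride should take the primary C6s hydroxyl and leave the flanked secondary C4s hydroxyl free.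

Step 6
Reactants: 9 methyl 6-O-(tert-butyldimethylsilyl)-2,3-di-O-(4-methoxybenzyl)-α-D-glucopyranoside
Product: 10 methyl 6-O-(tert-butyldimethylsilyl)-2,3-di-O-(4-methoxybenzyl)-α-D-xylo-hexopyranosid-4-ulose
Conditions: Dess–Martin periodinane, CH2Cl2, 0 °C → rt
Reagents that add atoms: none
Why: Dess–Martin oxidation of the one free secondary alcohol under near-neutral conditions, which should avoid β-elimination of the C6s silyloxy group and epimerisation at C3s or C5s.

Step 7
Reactants: 5 (Z)-1-bromoheptadec-8-ene; 10 methyl 6-O-(tert-butyldimethylsilyl)-2,3-di-O-(4-methoxybenzyl)-α-D-xylo-hexopyranosid-4-ulose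
Product: 12 methyl 6-O-(tert-butyldimethylsilyl)-4-C-[(Z)-heptadec-8-en-1-yl]-2,3-di-O-(4-methoxybenzyl)-α-D-galactopyranoside, via (Z)-heptadec-8-en-1-ylmagnesium bromide 11 (not isolated)
Conditions: 5 (2 equiv), Mg, I2 (cat.), THF, 45 °C; then 10, THF, −78 °C → 0 °C; aq. NH4Cl
Reagents that add atoms: none
Why: Grignard 1,2-addition; primary alkylmagnesium halides are expected to approach this α-configured pyranosid-4-ulose along the equatorial trajectory, since the axial path meets the syn-axial H2s and the solvated reagent can bridge the carbonyl oxygen with a neighbouring ether oxygen, so the chain should end up equatorial and the new tertiary hydroxyl axial (D-galacto, which is C6 of the target with R configuration).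

Step 8
Reactants: 12 methyl 6-O-(tert-butyldimethylsilyl)-4-C-[(Z)-heptadec-8-en-1-yl]-2,3-di-O-(4-methoxybenzyl)-α-D-galactopyranoside
Product: 13 methyl 4-C-[(Z)-heptadec-8-en-1-yl]-2,3-di-O-(4-methoxybenzyl)-α-D-galactopyranoside
Conditions: TBAF, THF, 0 °C → rt
Reagents that add atoms: none
Why: Fluoride-induced cleavage of the primary silyl ether; PMB ethers, the glycoside and the alkene are inert to TBAF.

Step 9
Reactants: 13 methyl 4-C-[(Z)-heptadec-8-en-1-yl]-2,3-di-O-(4-methoxybenzyl)-α-D-galactopyranoside
Product: 14 methyl 6-deoxy-4-C-[(Z)-heptadec-8-en-1-yl]-6-iodo-2,3-di-O-(4-methoxybenzyl)-α-D-galactopyranoside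
Conditions: PPh3 (1.5 equiv), imidazole, I2 (1.3 equiv, added last in portions), toluene, rt → 60 °C, dark
Reagents that add atoms: iodine, II
Why: Garegg–Samuelsson iodination replaces only the primary hydroxyl (SN2 at the CH2 group), the tertiary C4s hydroxyl being too hindered for activation; keeping iodine below the phosphine and excluding light should protect the (Z)-alkene.

Step 10
Reactants: 14 methyl 6-deoxy-4-C-[(Z)-heptadec-8-en-1-yl]-6-iodo-2,3-di-O-(4-methoxybenzyl)-α-D-galactopyranoside
Product: 15 methyl 6-deoxy-4-C-[(Z)-heptadec-8-en-1-yl]-2,3-di-O-(4-methoxybenzyl)-β-L-arabino-hex-5-enopyranoside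
Conditions: DBU, THF, reflux
Reagents that add atoms: none
Why: E2 dehydroiodination across C5s–C6s (axial H5s anti to the C–I bond) gives the exocyclic enol ether; an amidine base does not ionise the tertiary alcohol, so ether formation onto C6s should not compete.

Step 11
Reactants: 15 methyl 6-deoxy-4-C-[(Z)-heptadec-8-en-1-yl]-2,3-di-O-(4-methoxybenzyl)-β-L-arabino-hex-5-enopyranoside
Product: 18 (2R,3R,4S,5S)-2-[(Z)-heptadec-8-en-1-yl]-2,5-dihydroxy-3,4-bis[(4-methoxybenzyl)oxy]cyclohexan-1-one, via organomercurial hemiketal 16 (not isolated), via α-mercurio keto-aldehyde 17 (not isolated)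
Conditions: Hg(OCOCF3)2 (10 mol %), acetone/H2O (4:1), rt
Reagents that add atoms: water, O
Why: Ferrier carbocyclization: divalent mercury adds to the electron-rich exocyclic enol ether (Hg at C6s, water at C5s) to give hemiketal 16, which collapses to the ketone with opening of the pyranose and loss of methanol from C1s, leaving the α-mercurio ketone–aldehyde 17. The mercury-bound enolate carbon C6s then adds to the C1s aldehyde in a 6-(enolexo)-exo-trig aldol that closes the only new ring, the six-membered carbocycle, and makes the C6s–C1s bond (C2–C3 of the target), after which divalent mercury is released and turns over. The closest known reaction type is the Hg(OCOCF3)2- or PdCl2-catalysed rearrangement of O-benzylated methyl 6-deoxyhex-5-enopyranosides into 5-hydroxy-2,3,4-trioxygenated cyclohexanones. The one new stereocentre, the C5 carbinol of 18, is expected mainly cis to the C4 ether through a chair-like transition state in which mercury bridges the enolate and aldehyde oxygens, and it is of no consequence because step 12 removes it; C2s, C3s and C4s take no part and pass on unchanged. Regioselectivity is fixed by the quaternary C4s, which leaves C6s as the only enolisable position next to the ketone. The step needs chemoselective mercuration of the enol ether over the remote (Z)-alkene and the PMB arenes, which the far higher nucleophilicity of the enol ether and the low mercury loading should secure; the free tertiary hydroxyl can only form a reversible five-membered lactol with the aldehyde.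

Step 12
Reactants: 18 (2R,3R,4S,5S)-2-[(Z)-heptadec-8-en-1-yl]-2,5-dihydroxy-3,4-bis[(4-methoxybenzyl)oxy]cyclohexan-1-one
Product: 20 (4S,5R,6R)-6-[(Z)-heptadec-8-en-1-yl]-6-hydroxy-4,5-bis[(4-methoxybenzyl)oxy]cyclohex-2-en-1-one, via secondary mesylate 19 (not isolated)
Conditions: MsCl (1.3 equiv), Et3N, CH2Cl2, 0 °C → rt
Reagents that add atoms: none
Why: Mesylation of the secondary β-hydroxyl (the hindered tertiary α-hydroxyl should not react with a small excess at low temperature) and E1cB loss of methanesulfonate through the only available enolate give the conjugated enone; the quaternary α-carbon cannot epimerise.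

Step 13
Reactants: 20 (4S,5R,6R)-6-[(Z)-heptadec-8-en-1-yl]-6-hydroxy-4,5-bis[(4-methoxybenzyl)oxy]cyclohex-2-en-1-one
Product: 21 pleiogenone A, (4S,5R,6R)-6-[(Z)-heptadec-8-en-1-yl]-4,5,6-trihydroxycyclohex-2-en-1-one
Conditions: DDQ (2.6 equiv), CH2Cl2/pH 7 phosphate buffer (10:1), 0 °C → rt
Reagents that add atoms: none
Why: Oxidative PMB cleavage: DDQ oxidises the electron-rich benzylic positions and the water present hydrolyses them to 4-methoxybenzaldehyde and the free hydroxyls, under buffered neutral conditions that the enone, the tertiary ketol and the isolated (Z)-alkene should tolerate.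

**Compound list**

1 | 1-decyne | CCCCCCCCC#C | starting material
2 | 1,7-dibromoheptane | BrCCCCCCCBr | starting material
3 | lithium dec-1-ynide (in situ) | [Li]C#CCCCCCCCC | intermediate
4 | 1-bromoheptadec-8-yne | BrCCCCCCCC#CCCCCCCCC | intermediate
5 | (Z)-1-bromoheptadec-8-ene | BrCCCCCCC/C=C\CCCCCCCC | intermediate
6 | methyl 4,6-O-[(R)-benzylidene]-α-D-glucopyranoside | CO[C@H]1O[C@@H]2CO[C@@H](c3ccccc3)O[C@H]2[C@H](O)[C@H]1O | starting material
7 | methyl 4,6-O-[(R)-benzylidene]-2,3-di-O-(4-methoxybenzyl)-α-D-glucopyranoside | CO[C@H]1O[C@@H]2CO[C@@H](c3ccccc3)O[C@H]2[C@H](OCc4ccc(OC)cc4)[C@H]1OCc5ccc(OC)cc5 | intermediate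
8 | methyl 2,3-di-O-(4-methoxybenzyl)-α-D-glucopyranoside | CO[C@H]1O[C@H](CO)[C@@H](O)[C@H](OCc2ccc(OC)cc2)[C@H]1OCc3ccc(OC)cc3 | intermediate
9 | methyl 6-O-(tert-butyldimethylsilyl)-2,3-di-O-(4-methoxybenzyl)-α-D-glucopyranoside | CO[C@H]1O[C@H](CO[Si](C)(C)C(C)(C)C)[C@@H](O)[C@H](OCc2ccc(OC)cc2)[C@H]1OCc3ccc(OC)cc3 | intermediate
10 | methyl 6-O-(tert-butyldimethylsilyl)-2,3-di-O-(4-methoxybenzyl)-α-D-xylo-hexopyranosid-4-ulose | CO[C@H]1O[C@H](CO[Si](C)(C)C(C)(C)C)C(=O)[C@H](OCc2ccc(OC)cc2)[C@H]1OCc3ccc(OC)cc3 | intermediate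
11 | (Z)-heptadec-8-en-1-ylmagnesium bromide (in situ) | CCCCCCCC/C=C\CCCCCCC[Mg]Br | intermediate
12 | methyl 6-O-(tert-butyldimethylsilyl)-4-C-[(Z)-heptadec-8-en-1-yl]-2,3-di-O-(4-methoxybenzyl)-α-D-galactopyranoside (axial tertiary OH; equatorial chain) | CO[C@H]1O[C@H](CO[Si](C)(C)C(C)(C)C)[C@@](O)(CCCCCCC/C=C\CCCCCCCC)[C@H](OCc2ccc(OC)cc2)[C@H]1OCc3ccc(OC)cc3 | intermediate
13 | methyl 4-C-[(Z)-heptadec-8-en-1-yl]-2,3-di-O-(4-methoxybenzyl)-α-D-galactopyranoside | CO[C@H]1O[C@H](CO)[C@@](O)(CCCCCCC/C=C\CCCCCCCC)[C@H](OCc2ccc(OC)cc2)[C@H]1OCc3ccc(OC)cc3 | intermediate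
14 | methyl 6-deoxy-4-C-[(Z)-heptadec-8-en-1-yl]-6-iodo-2,3-di-O-(4-methoxybenzyl)-α-D-galactopyranoside | CO[C@H]1O[C@H](CI)[C@@](O)(CCCCCCC/C=C\CCCCCCCC)[C@H](OCc2ccc(OC)cc2)[C@H]1OCc3ccc(OC)cc3 | intermediate
15 | methyl 6-deoxy-4-C-[(Z)-heptadec-8-en-1-yl]-2,3-di-O-(4-methoxybenzyl)-β-L-arabino-hex-5-enopyranoside (5-ene of the α-D-galactoside; axial OMe) | CO[C@H]1OC(=C)[C@@](O)(CCCCCCC/C=C\CCCCCCCC)[C@H](OCc2ccc(OC)cc2)[C@H]1OCc3ccc(OC)cc3 | intermediate
16 | C5s hemiketal of 15 bearing a trifluoroacetoxymercurio group on C6s (in situ; C5s configuration undefined) | CO[C@H]1OC(O)(C[Hg]OC(=O)C(F)(F)F)[C@@](O)(CCCCCCC/C=C\CCCCCCCC)[C@H](OCc2ccc(OC)cc2)[C@H]1OCc3ccc(OC)cc3 | intermediate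
17 | 6-deoxy-4-C-[(Z)-heptadec-8-en-1-yl]-2,3-di-O-(4-methoxybenzyl)-6-(trifluoroacetoxymercurio)-L-arabino-hexos-5-ulose, open chain (in situ) | O=C[C@H](OCc1ccc(OC)cc1)[C@@H](OCc1ccc(OC)cc1)[C@](O)(CCCCCCC/C=C\CCCCCCCC)C(=O)C[Hg]OC(=O)C(F)(F)F | intermediate
18 | (2R,3R,4S,5S)-2-[(Z)-heptadec-8-en-1-yl]-2,5-dihydroxy-3,4-bis[(4-methoxybenzyl)oxy]cyclohexan-1-one | CCCCCCCC/C=C\CCCCCCC[C@]1(O)C(=O)C[C@H](O)[C@H](OCc2ccc(OC)cc2)[C@H]1OCc3ccc(OC)cc3 | intermediate
19 | C5 methanesulfonate of 18 (in situ) | CCCCCCCC/C=C\CCCCCCC[C@]1(O)C(=O)C[C@H](OS(C)(=O)=O)[C@H](OCc2ccc(OC)cc2)[C@H]1OCc3ccc(OC)cc3 | intermediate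
20 | (4S,5R,6R)-6-[(Z)-heptadec-8-en-1-yl]-6-hydroxy-4,5-bis[(4-methoxybenzyl)oxy]cyclohex-2-en-1-one | CCCCCCCC/C=C\CCCCCCC[C@]1(O)C(=O)C=C[C@H](OCc2ccc(OC)cc2)[C@H]1OCc3ccc(OC)cc3 | intermediate
21 | pleiogenone A, (4S,5R,6R)-6-[(Z)-heptadec-8-en-1-yl]-4,5,6-trihydroxycyclohex-2-en-1-one | CCCCCCCC/C=C\CCCCCCC[C@]1(O)C(=O)C=C[C@H](O)[C@H]1O | target

**Step count.** Total: 13 steps. Longest linear sequence: 11 steps (6 → 21, steps 3–13); the two-step side branch 1 → 5 joins at step 7.

**Steps most likely to fail**

Step 11. The ring closure may stall in two ways. Mercury may be consumed by the chain alkene, or the opened keto-aldehyde may rest as its lactol on the tertiary hydroxyl and decompose before the aldol takes place. The fallback separates hydration from ring closure and uses no metal. It sets out from 15: dilute aqueous H2SO4 in acetone at rt should hydrate the enol ether by protonation at C6s and release methanol, giving the keto-aldehyde 6-deoxy-4-C-[(Z)-heptadec-8-en-1-yl]-2,3-di-O-(4-methoxybenzyl)-L-arabino-hexos-5-ulose F1. Catalytic DBU in CH2Cl2 at 0 °C should then close the ring by an intramolecular aldol addition of the methyl ketone enolate, the only one the ketone can form, onto the aldehyde. The fallback comes back to the route at 18.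

Step 7. The addition may suffer from poor facial selectivity, with axial delivery giving the gluco-configured tertiary alcohol, or the basic reagent may enolise the dialkoxy ketone and trigger β-elimination. The fallback builds the tertiary centre in two stages with the small and large nucleophiles exchanged, and it sets out from 10 and from 1.
- Trimethylsulfoxonium iodide and NaH in DMSO/THF (Corey–Chaykovsky epoxidation, reversible addition, equatorial C–C bond) should convert 10 into the spiro-epoxide methyl 4,4'-anhydro-6-O-(tert-butyldimethylsilyl)-4-C-(hydroxymethyl)-2,3-di-O-(4-methoxybenzyl)-α-D-galactopyranoside F2, whose oxirane oxygen is axial.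
- The chain, one carbon shorter, is made as in steps 1 and 2: 3 (from 1) is alkylated with 1,6-dibromohexane to give 1-bromohexadec-7-yne F3, and Lindlar semihydrogenation gives (Z)-1-bromohexadec-7-ene F4.
- F4 is converted with Mg in THF into (Z)-hexadec-7-en-1-ylmagnesium bromide F5, which with CuI (cat.) at −30 °C should open F2 at its CH2 terminus without touching the C4s–O bond.
The fallback comes back to the route at 12.

Step 13. The oxidised benzylic position at C5–O may be captured by the neighbouring cis tertiary hydroxyl, giving a 4-methoxybenzylidene acetal and then a benzoate, or the liberated allylic alcohol may be oxidised further. The fallback replaces oxidation by acidolysis. It sets out from 20: TFA/CH2Cl2 (1:9) with anisole at 0 °C should ionise both PMB ethers and transfer the 4-methoxybenzyl cations to the arene scavenger, a pathway in which neither acetal formation nor over-oxidation is possible. The fallback comes back to the route at 21 and makes no new compound.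

**Further compounds**

F1 | step 11 | 6-deoxy-4-C-[(Z)-heptadec-8-en-1-yl]-2,3-di-O-(4-methoxybenzyl)-L-arabino-hexos-5-ulose (open-chain form) | O=C[C@H](OCc1ccc(OC)cc1)[C@@H](OCc1ccc(OC)cc1)[C@](O)(CCCCCCC/C=C\CCCCCCCC)C(C)=O
F2 | step 7 | methyl 4,4'-anhydro-6-O-(tert-butyldimethylsilyl)-4-C-(hydroxymethyl)-2,3-di-O-(4-methoxybenzyl)-α-D-galactopyranoside | CO[C@H]1O[C@H](CO[Si](C)(C)C(C)(C)C)[C@@]2(CO2)[C@H](OCc3ccc(OC)cc3)[C@H]1OCc4ccc(OC)cc4
F3 | step 7 | 1-bromohexadec-7-yne | BrCCCCCCC#CCCCCCCCC
F4 | step 7 | (Z)-1-bromohexadec-7-ene | BrCCCCCC/C=C\CCCCCCCC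
F5 | step 7 | (Z)-hexadec-7-en-1-ylmagnesium bromide | CCCCCCCC/C=C\CCCCCC[Mg]Br
F0 | step 13 | none | none
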